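I began from what cannot happen: by the reactions considered, each target takes up one coupling partner and one substrate, so the target of a flask cannot pass what the smaller of these two charges provides. Substrate binds free catalyst reversibly to give catalyst intermediate A, coupling partner turns that into catalyst intermediate B, and catalyst intermediate B releases target and free catalyst. Free catalyst, coupling partner and target can also give over-reaction product.

the same everywhere: substrate 0.40 M; free catalyst 0.40 mM (in portions, 3)
- cedar: coupling partner 0.14 M; run made earlier; portions every 4.0 min
- alder: coupling partner 0.98 M; run made earlier; portions every 4.0 min
- ochre: coupling partner 0.100 M; the portions of free catalyst follow each other after 4.0 min, the first at the start; time 2.5 h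
- red: coupling partner 0.200 M; the portions of free catalyst follow each other after 4.0 min, the first at the start; time 2.5 h
- teal: coupling partner 0.400 M; the portions of free catalyst follow each other after 4.0 min, the first at the start; time 2.5 h
- blue: coupling partner 0.800 M; the portions of free catalyst follow each other after 4.0 min, the first at the start; time 2.5 h

| run | time / min | target / % |
|---|---|---|
| cedar | 12.0 | 17.4 |
| cedar | 40.0 | 33.0 |
| cedar | 60.0 | 34.4 |
| cedar | 120 | 34.3 |
| alder | 25.0 | 35.4 |
| alder | 50.0 | 10.1 |
| alder | 80.0 | 3.5 |
| alder | 120 | 1.2 |

(standard deviation of a reading: 0.3 percentage points)

- reactions considered so far: coupling partner + free catalyst + target -> free catalyst + over-reaction product; catalyst intermediate B -> free catalyst + target; coupling partner + catalyst intermediate A -> catalyst intermediate B; substrate + free catalyst <-> catalyst intermediate A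
- "hardly changes" means that all values lie within two and a half points (for a concentration: within two and a half percent of the largest)

My rule of thumb was the partner ceiling, the charge of coupling partner divided by the charge of substrate, which for ochre is 25.0%. It treats coupling partner as the limiting reagent. For cedar it gives 35.0%, and the cedar readings stood at 34.4% after 60.0 min and 34.3% after 120 min, so the target stopped just beneath the ceiling and stayed there.

The rule stops where the ratio of the two charges reaches 1.00, which is teal's ratio, since beyond it substrate is the smaller charge. Blue stands at 2.00 and alder at 2.45. Alder shows what lies past that border: its target read 35.4% after 25.0 min but 1.2% after 120 min. So I committed to ochre and red just under their ceilings of 25.0% and 50.0%, to teal somewhat under full conversion, and to blue far down, as in alder. These were bounds and a direction, not the forecast's numbers.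

- amount of target at the end, in percent of the substrate charged for ochre, red, teal, blue, in this order
- how the row runs (rises, then falls / hardly changes / falls all the way / falls, then rises / rises all the way)

The forecast gave 24.6%, 48.4%, 84% and 10%, a row that rises, then falls. Of blue it said “excess partner destroys target”.

The flasks gave 24.7%, 48.2%, 82.0% and 8.56%, a row that rises, then falls, turning at 0.43 M of coupling partner.

    coupling partner + free catalyst + target → free catalyst + over-reaction product (k = 8.20 /M²/s)
    catalyst intermediate B → free catalyst + target (k = 28.0 /s)
    coupling partner + catalyst intermediate A → catalyst intermediate B (k = 4.10 /M/s)
    substrate + free catalyst ⇌ catalyst intermediate A (K = 100 /M, k = 16.0 /M/s)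

Ochre ended at 24.7% against its ceiling of 25.0%, and red at 48.2% against 50.0%. With the whole charges counted as present at once, ochre's target had a half-life of 0.59 h by the over-reaction path, shorter than the 2.5 h of the run. In the running ochre flask at 0.193 h, however, coupling partner had a half-life of 19 h by that path, longer than the 2.5 h of the run, and ochre ended with 0.135% of the substrate charged as over-reaction product.

The runs stem from a simulated flask for substances that don't exist; scatter was added.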